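**Amounts first.** Of the two charges so far, the larger gives less target in percent of the charge: at 5.00 d the violet run, charged 0.10 M, reads 11.3%, and the blue run, charged 0.15 M, reads 9.0%.

| setting | violet | blue | flask |
|---|---|---|---|
| substrate | 0.10 M | 0.15 M | 0.20 M |
| gas phase | 110 mM (held) | 110 mM (held) | 110 mM (held) |
| remark | run made earlier | run made earlier |  |
| time |  |  | 5.0 d |

| run | time / d | target / % | substrate / % |
|---|---|---|---|
| violet | 0.625 | 2.4 | 75.1 |
| violet | 1.67 | 6.9 | 52.3 |
| violet | 3.00 | 10.4 | 37.5 |
| violet | 5.00 | 11.3 | 27.2 |
| blue | 0.625 | 2.2 | 68.6 |
| blue | 1.67 | 5.5 | 42.8 |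
| blue | 3.00 | 7.3 | 30.5 |
| blue | 5.00 | 9.0 | 21.1 |

(each reading ± 0.5 percentage points)

- at the start none of the gas phase is in solution

- target at 5.0 d, in percent of the substrate charged
- concentration of dissolved gas in solution at 2.5 d, in percent of saturation
- the change that raises the amount of target at 5.0 d, in percent of the substrate charged most ("none" if none brings more than 2 percentage points) (north / north-west / none)
- amount of target at 5.0 d, in percent of the substrate charged, after north

- north: doubling the saturation concentration of gas phase, all else as stated
- north-west: doubling the transfer coefficient of the gas phase, all else as stated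

**One number.** The reciprocal of the substrate fraction climbs roughly linearly in time, so I read an overall second-order constant k from violet's last reading: 5.35 L mol⁻¹ d⁻¹. For the flask 5.35: this D = k·c·t, with c the charge and t the time, counts the starting lifetimes of the substrate that fit into the run, a Damköhler number.

**Both ends.** At small D the substrate stays near its charge, so its mean fraction over the run is near one. At large D the substrate fraction falls as one over one plus D, and its mean over the run goes as ln D over D. Joined, the mean is F, the logarithm of one plus D, divided by D, and for runs of 5.0 d I take target = G·F, with G a constant fitted to one reading, not a level that any flask reaches. Violet, with D of 2.68, gives G = 23.2%.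

**The test.** Blue, with D of 4.01, comes out at 9.32% against its reading of 9.0%, with scatter 0.5 percentage points. For the flask I reckon 8.02%. D holds no gas term, so the gas questions lie outside it.

**The forecast.** It says 7.3%, below my figure, then 96%, north and 13.5%, on the ground that “Gas uptake is small against transfer”.

**The flask.** It gives 7.14%, 39.0%, north (a gain of 6.2 points, against 2.9 points for north-west) and 13.4%.

    gas phase ⇌ dissolved gas, rate k1*(csat - [dissolved gas]) (kL = 0.0106 h⁻¹)
    substrate + dissolved gas ⇌ target (K = 5.70 L mol⁻¹, k = 0.437 L mol⁻¹ h⁻¹)
    2 substrate → homo dimer (k = 0.0936 L mol⁻¹ h⁻¹)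

**Not at rest.** At 5.0 d the flask holds 16.9% substrate, where one over one plus D gives 15.7%, and dissolved gas stands at 0.0736 M, below 110 mM. At 50.0 d D becomes 53.5, which gives 1.83%; the flask holds 3.13% substrate, target has fallen to 1.99%, and homo dimer, each counted as two substrate, stands at 94.9%. The neighbour charged 0.050 M, with D of 1.34, reckons to 42.7% substrate and 14.7% target at 5.0 d, and holds 39.5% and 16.7%.

The runs come from a simulation for substances that don't exist, noise included.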